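With one enantiomer reacting faster and no exchange between the two, a product excess cannot hold level while conversion climbs: the substrate left grows poor in the enantiomer that reacts first. In this flask Q dissolves to J, J with Z turns E into G and X into L, and D interconverts E and X.

in all of them: E 0.22 M; X 0.22 M; Z 0.5 mol%

| run | Q | D | remark | time |
|---|---|---|---|---|
| north | 3 equiv | 0.5 mol% | the very flask that is asked about, followed so far |  |
| north-east | 3 equiv | 0.25 mol% | run made earlier |  |
| flask | 3.00 equiv | 0.5 mol% |  | 30 min |

| run | time / min | G / % | L / % |
|---|---|---|---|
| north | 1.33 | 0 | 2 |
| north | 2.50 | 1 | 0 |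
| north | 4.00 | 2 | 3 |
| north | 8.00 | 9 | 3 |
| north | 15.0 | 19 | 8 |
| north-east | 2.50 | 3 | 1 |
| north-east | 8.00 | 6 | 6 |
| north-east | 15.0 | 16 | 2 |
| north-east | 20.0 | 24 | 10 |
| north-east | 30.0 | 40 | 13 |

(readings scatter by 2 percentage points)

- Z is single-handed; E and X are mirror images of each other, charged as a racemate, each of them at the stated concentration
- given per volume of solution although it is solid: Q
- steps that have been proposed: J + Z + E -> Z + G; J + Z + X -> Z + L; E + D <-> X + D; Q <-> J
- at the start none of Q is in solution
- an excess is the difference of the two amounts in percent of their sum
- an excess is below zero if the other one leads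

1. G and L together, in percent of the E and X charged together, at 30 min
2. excess of G over L in the product at 30 min
3. whether the exchange between E and X keeps pace with the reaction: how far the product's excess at 30 min gets from its value without exchange to its value with instant exchange (above 80% keeps pace, below 20% hardly takes part, else lags behind)

The north-east run, with 0.25 mol% of D, read an excess of 47.1% pooled up to 15.0 min and 50.9% at 30.0 min, so, within a large scatter, it did not fall. I therefore judged that exchange keeps pace there, and more surely in this flask with 0.5 mol% of D. Then E and X stay level, and G formed per L formed, the selectivity factor s, is constant: the last reading gives 3.08. The excess is (s − 1)/(s + 1), or 50.9%. For the total I took the north-east reading, 53.0%, as my estimate for this flask, whose recipe differs from that run's in D.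

The forecast said 58%, 52% and lags behind: “Exchange probably lags behind, though the data cannot settle this firmly.”

The flask gave 50.9%, an excess of 54.1%, and keeps pace, at 98% of the way.

    J + Z + E → Z + G (k = 859 M⁻² min⁻¹)
    J + Z + X → Z + L (k = 254 M⁻² min⁻¹)
    E + D ⇌ X + D, rate k3*[D]*[E] forward; the back reaction follows from the equilibrium constant (k = 1560 M⁻¹ min⁻¹)
    Q ⇌ J, rate k4*(cs4 - [J]) while solid is left; crystals form when [J] > cs4 (solubility = 0.110 M, k = 0.129 min⁻¹)

At 30.0 min this flask held E 24.4% and X 24.7%. On the neighbour with 0.3 mol% of Z, which reached a total of 40.9%, my s splits the product into G 30.9% and L 10.0%, with the excess at 50.9%. At 30.0 min that neighbour held G 31.5% and L 9.37%, an excess of 54.2%.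

(The earlier runs and the new flask were computed for an exercise.)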